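## Retrosynthetic overview

1. The target comes from removal of two triethylsilyl ethers; the C6–C7 bond is made by a palladium-catalysed Suzuki–Miyaura coupling of a ring (Z)-enol triflate with an (E)-alkenylboronate, which fixes 7Z and 5E.
2. The ring triflate comes from a 2-bromo-4-hydroxy-4-alkylcyclopentenone by C8 formylation and chelation-controlled O-triflation; that bromoenone comes from carbonyl transposition of an α'-hydroxy vinylogous ester.
3. The α'-hydroxy vinylogous ester comes from 2-bromo-3-methoxycyclopentenone by α'-alkylation with (2Z,5Z)-octadienyl bromide (C12–C13) and asymmetric enolate hydroxylation (C12).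
4. The dienyl bromide comes from prop-2-yn-1-ol and 1-bromopent-2-yne (copper-catalysed coupling, semi-hydrogenation). The boronate comes from succinic anhydride and ethynyltrimethylsilane (acyl Sonogashira coupling, asymmetric transfer hydrogenation for C4, hydroboration).
5. Rings: the single carbocycle is bought as 3-methoxycyclopent-2-enone and refunctionalised; no ring is formed in the route.

Of the two dichlorocamphorsulfonyl oxaziridine antipodes, the one meant oxidises the enolate face that gives the (S) tertiary alcohol; a first run shows which it is.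

Position labels C1–C20 are prostanoid positions of the target (C1 ester carbon, C8–C12 ring, C13–C20 octadienyl chain).

## Route

Step 1
Reactants: 1 prop-2-yn-1-ol; 2 1-bromopent-2-yne
Product: 3 octa-2,5-diyn-1-ol
Conditions: CuI (10 mol %), NaI (10 mol %), Cs2CO3 (1.2 equiv), DMF, 23 °C
Reagents that add atoms: none
Why: Copper-catalysed coupling of a terminal alkyne with a propargylic bromide (skipped-diyne synthesis) goes through a copper acetylide that displaces bromide at CH2.

Step 2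
Reactants: 3 octa-2,5-diyn-1-ol
Product: 4 (2Z,5Z)-octa-2,5-dien-1-ol
Conditions: Ni(OAc)2·4H2O (20 mol %), NaBH4 (20 mol %) (Ni2B formed in situ), H2NCH2CH2NH2, H2 (1 atm), EtOH, 23 °C
Reagents that add atoms: none
Why: Nickel boride semi-hydrogenation adds H2 syn to each alkyne and stops at the alkene when ethylenediamine is present, which sets both Z double bonds.

Step 3
Reactants: 4 (2Z,5Z)-octa-2,5-dien-1-ol
Product: 5 (2Z,5Z)-1-bromoocta-2,5-diene
Conditions: CBr4, PPh3, CH2Cl2, 0 °C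
Reagents that add atoms: tetrabromomethane, BrC(Br)(Br)Br
Why: Appel bromination replaces the primary allylic hydroxyl by SN2 at 0 °C without allylic shift or Z to E isomerisation.

Step 4
Reactants: 6 3-methoxycyclopent-2-en-1-one
Product: 7 2-bromo-3-methoxycyclopent-2-en-1-one
Conditions: N-bromosuccinimide, CH2Cl2, 0 → 23 °C
Reagents that add atoms: N-bromosuccinimide, O=C1CCC(=O)N1Br
Why: Electrophilic α-bromination of a vinylogous ester occurs only at the enol-ether-like C2; this places the bromine (later C10) before any other alkene is present.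

Step 5
Reactants: 7 2-bromo-3-methoxycyclopent-2-en-1-one; 5 (2Z,5Z)-1-bromoocta-2,5-diene
Product: 9 rac-2-bromo-3-methoxy-5-[(2Z,5Z)-octa-2,5-dien-1-yl]cyclopent-2-en-1-one, via lithium enolate 8 (not isolated)
Conditions: LiN(i-Pr)2, THF, −78 °C; then 5, DMPU, −78 → −20 °C
Reagents that add atoms: none
Why: Stork–Danheiser kinetic α'-deprotonation gives the cross-conjugated enolate, which is C-alkylated by the allylic bromide (SN2) to form C12–C13; the new centre is racemic and is erased in step 6.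

Step 6
Reactants: 9 rac-2-bromo-3-methoxy-5-[(2Z,5Z)-octa-2,5-dien-1-yl]cyclopent-2-en-1-one
Product: 11 (5S)-2-bromo-5-hydroxy-3-methoxy-5-[(2Z,5Z)-octa-2,5-dien-1-yl]cyclopent-2-en-1-one, via potassium enolate 10 (not isolated)
Conditions: KN(SiMe3)2, THF, −78 °C; then [(8,8-dichlorocamphoryl)sulfonyl]oxaziridine (the antipode that furnishes (5S)-11), −78 °C; aq. NH4Cl
Reagents that add atoms: [(8,8-dichlorocamphoryl)sulfonyl]oxaziridine (drawn without its configuration), CC1(C)C2CCC13CS(=O)(=O)N4OC34C2(Cl)Cl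
Why: Davis asymmetric enolate hydroxylation: the planar tetrasubstituted enolate attacks the oxaziridine oxygen in an open SN2-type transition state while the camphor cage shields one face, which sets the tertiary carbinol (5S here, 12R in the target); the reagent does not touch the Z alkenes at −78 °C.

Step 7
Reactants: 11 (5S)-2-bromo-5-hydroxy-3-methoxy-5-[(2Z,5Z)-octa-2,5-dien-1-yl]cyclopent-2-en-1-one
Product: 13 (4S)-2-bromo-4-hydroxy-4-[(2Z,5Z)-octa-2,5-dien-1-yl]cyclopent-2-en-1-one, via methoxy diol 12 (not isolated)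
Conditions: i-Bu2AlH (2.5 equiv), CH2Cl2, −78 → 0 °C; then 1 M HCl, THF, 0 → 23 °C
Reagents that add atoms: water, O
Why: Stork–Danheiser carbonyl transposition: 1,2-reduction of the vinylogous ester carbonyl, then acid-promoted ionisation and hydrolysis of the alkoxy allylic alcohol, gives the transposed α-bromoenone; the tertiary carbinol is not involved and keeps its configuration.

Step 8
Reactants: 13 (4S)-2-bromo-4-hydroxy-4-[(2Z,5Z)-octa-2,5-dien-1-yl]cyclopent-2-en-1-one
Product: 14 (4S)-2-bromo-4-[(2Z,5Z)-octa-2,5-dien-1-yl]-4-[(triethylsilyl)oxy]cyclopent-2-en-1-one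
Conditions: Et3SiOTf, 2,6-lutidine, CH2Cl2, −78 → 0 °C
Reagents that add atoms: triethylsilyl trifluoromethanesulfonate, CC[Si](CC)(CC)OS(=O)(=O)C(F)(F)F
Why: Silylation with a silyl triflate and a hindered base protects the hindered tertiary alcohol before enolate chemistry, at a temperature where the ketone is not enolised.

Step 9
Reactants: 14 (4S)-2-bromo-4-[(2Z,5Z)-octa-2,5-dien-1-yl]-4-[(triethylsilyl)oxy]cyclopent-2-en-1-one
Product: 17 (Z)-[(5R)-3-bromo-5-[(2Z,5Z)-octa-2,5-dien-1-yl]-2-oxo-5-[(triethylsilyl)oxy]cyclopent-3-en-1-ylidene]methyl trifluoromethanesulfonate, via lithium dienolate 15 (not isolated), via lithium formyl-enolate chelate 16 (not isolated)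
Conditions: LiN(SiMe3)2, THF, −78 °C; HCO2CH2CF3, −78 °C; then PhNTf2, −78 → 0 °C; aq. NH4Cl
Reagents that add atoms: 2,2,2-trifluoroethyl formate, O=COCC(F)(F)F; N-phenylbis(trifluoromethanesulfonimide), FC(F)(F)S(=O)(=O)N(c1ccccc1)S(=O)(=O)C(F)(F)F
Why: Claisen-type kinetic C-formylation of the α' lithium enolate gives a lithium-chelated β-keto aldehyde enolate whose formyl oxygen is held syn to the ring carbonyl, so O-triflation gives the Z enol triflate, which is also the less hindered isomer because the E isomer would press the triflate against quaternary C12.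

Step 10
Reactants: 18 succinic anhydride; 19 methanol
Product: 20 4-methoxy-4-oxobutanoic acid
Conditions: MeOH, reflux
Reagents that add atoms: none
Why: Alcoholysis of a cyclic anhydride gives the half ester cleanly.

Step 11
Reactants: 20 4-methoxy-4-oxobutanoic acid
Product: 21 methyl 4-chloro-4-oxobutanoate
Conditions: (COCl)2, DMF (cat.), CH2Cl2, 0 → 23 °C
Reagents that add atoms: oxalyl chloride, ClC(=O)C(Cl)=O
Why: Vilsmeier-type activation turns the acid into the acid chloride and leaves the methyl ester alone.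

Step 12
Reactants: 21 methyl 4-chloro-4-oxobutanoate; 22 ethynyltrimethylsilane
Product: 23 methyl 4-oxo-6-(trimethylsilyl)hex-5-ynoate
Conditions: PdCl2(PPh3)2 (2 mol %), CuI (4 mol %), Et3N (1.1 equiv), THF, 23 °C
Reagents that add atoms: none
Why: Acyl Sonogashira coupling: zerovalent palladium inserts into the acyl C–Cl bond, the copper acetylide transmetalates and reductive elimination gives the ynone.

Step 13
Reactants: 23 methyl 4-oxo-6-(trimethylsilyl)hex-5-ynoate
Product: 24 methyl (4S)-4-hydroxy-6-(trimethylsilyl)hex-5-ynoate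
Conditions: Ru[(S,S)-TsNCH(Ph)CH(Ph)NH](η6-p-cymene) (1 mol %), i-PrOH, 23 °C
Reagents that add atoms: none
Why: Noyori asymmetric transfer hydrogenation of an ynone: the (S,S)-diamine ruthenium hydride transfers H–/H+ through the six-membered bifunctional transition state with the alkyne in the place usually taken by an aryl group, which gives the (S) propargylic alcohol (C4).

Step 14
Reactants: 24 methyl (4S)-4-hydroxy-6-(trimethylsilyl)hex-5-ynoate
Product: 25 methyl (4S)-4-[(triethylsilyl)oxy]-6-(trimethylsilyl)hex-5-ynoate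
Conditions: Et3SiCl, imidazole, CH2Cl2, 0 → 23 °C
Reagents that add atoms: chlorotriethylsilane, CC[Si](Cl)(CC)CC
Why: Standard silylation of the secondary alcohol blocks lactonisation onto the methyl ester.

Step 15
Reactants: 25 methyl (4S)-4-[(triethylsilyl)oxy]-6-(trimethylsilyl)hex-5-ynoate
Product: 26 methyl (4S)-4-[(triethylsilyl)oxy]hex-5-ynoate
Conditions: K2CO3 (0.2 equiv), MeOH, 0 °C
Reagents that add atoms: none
Why: Base-catalysed methanolysis cleaves the C(sp)–Si bond selectively, while the O-triethylsilyl ether and the methyl ester survive at 0 °C.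

Step 16
Reactants: 26 methyl (4S)-4-[(triethylsilyl)oxy]hex-5-ynoate
Product: 27 methyl (4S,5E)-6-(4,4,5,5-tetramethyl-1,3,2-dioxaborolan-2-yl)-4-[(triethylsilyl)oxy]hex-5-enoate
Conditions: pinacolborane (1.2 equiv), Cp2Zr(H)Cl (10 mol %), Et3N (10 mol %), neat, 50 °C
Reagents that add atoms: pinacolborane, CC1(C)OBOC1(C)C
Why: Zirconium-catalysed hydroboration (syn hydrozirconation of the terminal alkyne, then Zr-to-B exchange) places boron at the terminal carbon and fixes the 5E geometry.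

Step 17
Reactants: 17 (Z)-[(5R)-3-bromo-5-[(2Z,5Z)-octa-2,5-dien-1-yl]-2-oxo-5-[(triethylsilyl)oxy]cyclopent-3-en-1-ylidene]methyl trifluoromethanesulfonate; 27 methyl (4S,5E)-6-(4,4,5,5-tetramethyl-1,3,2-dioxaborolan-2-yl)-4-[(triethylsilyl)oxy]hex-5-enoate (1.05 equiv)
Product: 28 methyl (4S,5E,7Z)-7-[(5R)-3-bromo-5-[(2Z,5Z)-octa-2,5-dien-1-yl]-2-oxo-5-[(triethylsilyl)oxy]cyclopent-3-en-1-ylidene]-4-[(triethylsilyl)oxy]hept-5-enoate
Conditions: PdCl2(dppf) (5 mol %), K3PO4 (3 equiv), degassed THF/H2O (10:1), 0 → 23 °C, dark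
Reagents that add atoms: none
Why: Proposed new method: site-selective, geometry-retentive Suzuki–Miyaura alkenylation of an exocyclic (Z)-β-keto-aldehyde enol triflate that carries an α-bromoenone in the same ring; bis-ligated zerovalent palladium (dppf) should enter the vinylogous acyl triflate by a polar addition–elimination type oxidative addition much faster than by three-centre insertion into the less activated C10–Br bond, the resulting cationic alkenyl divalent palladium can close a five-membered O=C9–C8=C7–Pd chelate that only the Z isomer can form and so holds that geometry, and base-assisted transmetalation from the boronate and reductive elimination then form C6–C7 with retention at both alkenes (7Z from 17, 5E from 27) without touching C12 or C4; the closest known reaction type is the stereoretentive Suzuki–Miyaura coupling of (Z)-enol triflates and tosylates of β-keto esters.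

Step 18
Reactants: 28 methyl (4S,5E,7Z)-7-[(5R)-3-bromo-5-[(2Z,5Z)-octa-2,5-dien-1-yl]-2-oxo-5-[(triethylsilyl)oxy]cyclopent-3-en-1-ylidene]-4-[(triethylsilyl)oxy]hept-5-enoate
Product: 29 methyl (4S,5E,7Z)-7-[(5R)-3-bromo-5-hydroxy-5-[(2Z,5Z)-octa-2,5-dien-1-yl]-2-oxocyclopent-3-en-1-ylidene]-4-hydroxyhept-5-enoate
Conditions: HF·pyridine, pyridine, THF, 0 °C, dark
Reagents that add atoms: none
Why: Buffered fluoride desilylation cleaves both triethylsilyl ethers under weakly acidic conditions that avoid lactonisation of the γ-hydroxy ester and E/Z isomerisation of the cross-conjugated dienone.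

## Compound list

1 | prop-2-yn-1-ol | C#CCO | starting material
2 | 1-bromopent-2-yne | CCC#CCBr | starting material
3 | octa-2,5-diyn-1-ol | CCC#CCC#CCO | intermediate
4 | (2Z,5Z)-octa-2,5-dien-1-ol | CC/C=C\C/C=C\CO | intermediate
5 | (2Z,5Z)-1-bromoocta-2,5-diene | CC/C=C\C/C=C\CBr | intermediate
6 | 3-methoxycyclopent-2-en-1-one | COC1=CC(=O)CC1 | starting material
7 | 2-bromo-3-methoxycyclopent-2-en-1-one | COC1=C(Br)C(=O)CC1 | intermediate
8 | lithium 5-bromo-4-methoxycyclopenta-1,4-dien-1-olate (α' enolate of 7) | [Li]OC1=CCC(OC)=C1Br | intermediate (not isolated)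
9 | rac-2-bromo-3-methoxy-5-[(2Z,5Z)-octa-2,5-dien-1-yl]cyclopent-2-en-1-one | CC/C=C\C/C=C\CC1CC(OC)=C(Br)C1=O | intermediate
10 | potassium 5-bromo-4-methoxy-2-[(2Z,5Z)-octa-2,5-dien-1-yl]cyclopenta-1,4-dien-1-olate (enolate of 9) | [K]OC1=C(C/C=C\C/C=C\CC)CC(OC)=C1Br | intermediate (not isolated)
11 | (5S)-2-bromo-5-hydroxy-3-methoxy-5-[(2Z,5Z)-octa-2,5-dien-1-yl]cyclopent-2-en-1-one | CC/C=C\C/C=C\C[C@@]1(O)C(=O)C(Br)=C(OC)C1 | intermediate
12 | (1S,2RS)-3-bromo-4-methoxy-1-[(2Z,5Z)-octa-2,5-dien-1-yl]cyclopent-3-ene-1,2-diol (both C2 epimers) | CC/C=C\C/C=C\C[C@@]1(O)C(O)C(Br)=C(OC)C1 | intermediate (not isolated)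
13 | (4S)-2-bromo-4-hydroxy-4-[(2Z,5Z)-octa-2,5-dien-1-yl]cyclopent-2-en-1-one | CC/C=C\C/C=C\C[C@@]1(O)C=C(Br)C(=O)C1 | intermediate
14 | (4S)-2-bromo-4-[(2Z,5Z)-octa-2,5-dien-1-yl]-4-[(triethylsilyl)oxy]cyclopent-2-en-1-one | CC/C=C\C/C=C\C[C@@]1(O[Si](CC)(CC)CC)C=C(Br)C(=O)C1 | intermediate
15 | lithium (3S)-5-bromo-3-[(2Z,5Z)-octa-2,5-dien-1-yl]-3-[(triethylsilyl)oxy]cyclopenta-1,4-dien-1-olate (α' enolate of 14) | CC/C=C\C/C=C\C[C@@]1(O[Si](CC)(CC)CC)C=C(Br)C(O[Li])=C1 | intermediate (not isolated)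
16 | lithium (Z)-[(5R)-3-bromo-5-[(2Z,5Z)-octa-2,5-dien-1-yl]-2-oxo-5-[(triethylsilyl)oxy]cyclopent-3-en-1-ylidene]methanolate (chelate, O syn to C=O) | CC/C=C\C/C=C\C[C@@]1(O[Si](CC)(CC)CC)C=C(Br)C(=O)/C1=C\O[Li] | intermediate (not isolated)
17 | (Z)-[(5R)-3-bromo-5-[(2Z,5Z)-octa-2,5-dien-1-yl]-2-oxo-5-[(triethylsilyl)oxy]cyclopent-3-en-1-ylidene]methyl trifluoromethanesulfonate | CC/C=C\C/C=C\C[C@@]1(O[Si](CC)(CC)CC)C=C(Br)C(=O)/C1=C\OS(=O)(=O)C(F)(F)F | intermediate
18 | succinic anhydride (oxolane-2,5-dione) | O=C1CCC(=O)O1 | starting material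
19 | methanol | CO | starting material
20 | 4-methoxy-4-oxobutanoic acid | COC(=O)CCC(=O)O | intermediate
21 | methyl 4-chloro-4-oxobutanoate | COC(=O)CCC(Cl)=O | intermediate
22 | ethynyltrimethylsilane | C#C[Si](C)(C)C | starting material
23 | methyl 4-oxo-6-(trimethylsilyl)hex-5-ynoate | COC(=O)CCC(=O)C#C[Si](C)(C)C | intermediate
24 | methyl (4S)-4-hydroxy-6-(trimethylsilyl)hex-5-ynoate | COC(=O)CC[C@H](O)C#C[Si](C)(C)C | intermediate
25 | methyl (4S)-4-[(triethylsilyl)oxy]-6-(trimethylsilyl)hex-5-ynoate | COC(=O)CC[C@H](O[Si](CC)(CC)CC)C#C[Si](C)(C)C | intermediate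
26 | methyl (4S)-4-[(triethylsilyl)oxy]hex-5-ynoate | COC(=O)CC[C@H](O[Si](CC)(CC)CC)C#C | intermediate
27 | methyl (4S,5E)-6-(4,4,5,5-tetramethyl-1,3,2-dioxaborolan-2-yl)-4-[(triethylsilyl)oxy]hex-5-enoate | COC(=O)CC[C@H](O[Si](CC)(CC)CC)/C=C/B1OC(C)(C)C(C)(C)O1 | intermediate
28 | methyl (4S,5E,7Z)-7-[(5R)-3-bromo-5-[(2Z,5Z)-octa-2,5-dien-1-yl]-2-oxo-5-[(triethylsilyl)oxy]cyclopent-3-en-1-ylidene]-4-[(triethylsilyl)oxy]hept-5-enoate | CC/C=C\C/C=C\C[C@@]1(O[Si](CC)(CC)CC)C=C(Br)C(=O)/C1=C\C=C\[C@@H](O[Si](CC)(CC)CC)CCC(=O)OC | intermediate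
29 | methyl (4S,5E,7Z)-7-[(5R)-3-bromo-5-hydroxy-5-[(2Z,5Z)-octa-2,5-dien-1-yl]-2-oxocyclopent-3-en-1-ylidene]-4-hydroxyhept-5-enoate | CC/C=C\C/C=C\C[C@@]1(O)C=C(Br)C(=O)/C1=C\C=C\[C@@H](O)CCC(=O)OC | target

## Step count and risks

Total step count: 18. Longest linear sequence: 10 (steps 1, 2, 3, 5, 6, 7, 8, 9, 17, 18).

The three steps most likely to fail:

**Step 6 (level of asymmetric induction at C12).** The fallback sets out from 9 and comes back at 11. The potassium enolate 10 is oxidised with achiral 3-phenyl-2-(phenylsulfonyl)oxaziridine (KN(SiMe3)2, THF, −78 °C) to give racemic 2-bromo-5-hydroxy-3-methoxy-5-[(2Z,5Z)-octa-2,5-dien-1-yl]cyclopent-2-en-1-one F1. The racemate is resolved by preparative supercritical-fluid chromatography on an amylose carbamate chiral stationary phase. The (5S) enantiomer is 11; its configuration is checked by the Mosher or X-ray method on a derivative before going on.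

**Step 9 (stability of the dienolate, and site and geometry of triflation).** The fallback sets out from 14 and comes back at 17, and uses no amide base for the C–C bond. Heating 14 with t-BuOCH(NMe2)2 in toluene at 60 °C gives (4R)-2-bromo-5-[(dimethylamino)methylidene]-4-[(2Z,5Z)-octa-2,5-dien-1-yl]-4-[(triethylsilyl)oxy]cyclopent-2-en-1-one F2. Brief hydrolysis with cold 1 M HCl in THF gives the isolable (4R,5Z)-2-bromo-5-(hydroxymethylidene)-4-[(2Z,5Z)-octa-2,5-dien-1-yl]-4-[(triethylsilyl)oxy]cyclopent-2-en-1-one F3. One equivalent of LiN(SiMe3)2 in THF at −78 °C then forms the lithium chelate 16, which is triflated with PhNTf2 to give 17.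

**Step 17 (the proposed coupling: C–OTf against C–Br selectivity, retention of 7Z).** The fallback uses the known aldol–dehydration route to cross-conjugated alkylidene cyclopentenones; it sets out from 14 and 26 and comes back at 28.
- Semi-hydrogenation of 26 (H2, Pd/CaCO3 poisoned with Pb(OAc)2, quinoline, EtOAc) gives methyl (4S)-4-[(triethylsilyl)oxy]hex-5-enoate F4.
- Cross-metathesis of F4 with acrolein (second-generation Hoveyda–Grubbs catalyst, RuCl2(H2IMes)(=CH–C6H4-2-O-i-Pr), CH2Cl2, 40 °C) gives methyl (4S,5E)-7-oxo-4-[(triethylsilyl)oxy]hept-5-enoate F5.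
- The lithium enolate 15 (from 14, LiN(SiMe3)2, THF, −78 °C) adds to F5 to give the aldol methyl (4S,5E)-7-[(5S)-3-bromo-5-[(2Z,5Z)-octa-2,5-dien-1-yl]-2-oxo-5-[(triethylsilyl)oxy]cyclopent-3-en-1-yl]-7-hydroxy-4-[(triethylsilyl)oxy]hept-5-enoate F6 as a diastereomer mixture.
- MsCl and Et3N in CH2Cl2 at 0 °C convert F6 to methyl (4S,5E)-7-[(5S)-3-bromo-5-[(2Z,5Z)-octa-2,5-dien-1-yl]-2-oxo-5-[(triethylsilyl)oxy]cyclopent-3-en-1-yl]-7-[(methylsulfonyl)oxy]-4-[(triethylsilyl)oxy]hept-5-enoate F7, which eliminates in the same flask.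
- The elimination gives 28 together with its 7E isomer, methyl (4S,5E,7E)-7-[(5R)-3-bromo-5-[(2Z,5Z)-octa-2,5-dien-1-yl]-2-oxo-5-[(triethylsilyl)oxy]cyclopent-3-en-1-ylidene]-4-[(triethylsilyl)oxy]hept-5-enoate F8. The two are separated by chromatography; this route gives no control of the 7-geometry, so the yield of 28 depends on the ratio.

Further compounds

F1 | step 6 | rac-2-bromo-5-hydroxy-3-methoxy-5-[(2Z,5Z)-octa-2,5-dien-1-yl]cyclopent-2-en-1-one | CC/C=C\C/C=C\CC1(O)C(=O)C(Br)=C(OC)C1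
F2 | step 9 | (4R)-2-bromo-5-[(dimethylamino)methylidene]-4-[(2Z,5Z)-octa-2,5-dien-1-yl]-4-[(triethylsilyl)oxy]cyclopent-2-en-1-one (enamine geometry not defined) | CC/C=C\C/C=C\C[C@@]1(O[Si](CC)(CC)CC)C=C(Br)C(=O)C1=CN(C)C
F3 | step 9 | (4R,5Z)-2-bromo-5-(hydroxymethylidene)-4-[(2Z,5Z)-octa-2,5-dien-1-yl]-4-[(triethylsilyl)oxy]cyclopent-2-en-1-one | CC/C=C\C/C=C\C[C@@]1(O[Si](CC)(CC)CC)C=C(Br)C(=O)/C1=C\O
F4 | step 17 | methyl (4S)-4-[(triethylsilyl)oxy]hex-5-enoate | COC(=O)CC[C@H](O[Si](CC)(CC)CC)C=C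
F5 | step 17 | methyl (4S,5E)-7-oxo-4-[(triethylsilyl)oxy]hept-5-enoate | COC(=O)CC[C@H](O[Si](CC)(CC)CC)/C=C/C=O
F6 | step 17 | methyl (4S,5E)-7-[(5S)-3-bromo-5-[(2Z,5Z)-octa-2,5-dien-1-yl]-2-oxo-5-[(triethylsilyl)oxy]cyclopent-3-en-1-yl]-7-hydroxy-4-[(triethylsilyl)oxy]hept-5-enoate (diastereomer mixture) | CC/C=C\C/C=C\C[C@@]1(O[Si](CC)(CC)CC)C=C(Br)C(=O)C1C(O)/C=C/[C@@H](O[Si](CC)(CC)CC)CCC(=O)OC
F7 | step 17 | methyl (4S,5E)-7-[(5S)-3-bromo-5-[(2Z,5Z)-octa-2,5-dien-1-yl]-2-oxo-5-[(triethylsilyl)oxy]cyclopent-3-en-1-yl]-7-[(methylsulfonyl)oxy]-4-[(triethylsilyl)oxy]hept-5-enoate (diastereomer mixture) | CC/C=C\C/C=C\C[C@@]1(O[Si](CC)(CC)CC)C=C(Br)C(=O)C1C(OS(C)(=O)=O)/C=C/[C@@H](O[Si](CC)(CC)CC)CCC(=O)OC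
F8 | step 17 | methyl (4S,5E,7E)-7-[(5R)-3-bromo-5-[(2Z,5Z)-octa-2,5-dien-1-yl]-2-oxo-5-[(triethylsilyl)oxy]cyclopent-3-en-1-ylidene]-4-[(triethylsilyl)oxy]hept-5-enoate | CC/C=C\C/C=C\C[C@@]1(O[Si](CC)(CC)CC)C=C(Br)C(=O)/C1=C/C=C/[C@@H](O[Si](CC)(CC)CC)CCC(=O)OC
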